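The percentage point of left-handed product, counted on both substrates together, is our unit for comparing these flasks.

| flask | left-handed substrate | right-handed substrate | reagent | remark | time |
|---|---|---|---|---|---|
| beta | 10 mM | 10 mM | 22 mM | run made earlier |  |
| delta | 5 mM | 5 mM | 22 mM | run made earlier |  |
| zeta | 20 mM | 20 mM | 22 mM | run made earlier |  |
| spring | 10 mM | 10 mM | 22.0 mM | everything together in a closed stirred flask, run for 3.0 d | 3.0 d |
| noon | 10 mM | 10 mM | 22.0 mM (fed, over 3.00 d) | a stirred flask in which reagent is dosed at a steady rate over 3.00 d without added volume, worked up at 3.0 d | 3.0 d |
| autumn | 10 mM | 10 mM | 22.0 mM | one stirred flow tank at steady state, fed with the mixture as stated, mean residence time 15.0 d |  |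
| winter | 10 mM | 10 mM | 22.0 mM | one stirred flow tank at steady state, fed with the mixture as stated, mean residence time 3.0 d |  |

beta run (percent of the left-handed substrate and right-handed substrate together charged)

| time / h | left-handed product / % | left-handed substrate / % |
|---|---|---|
| 4.00 | 7.9 | 22.2 |
| 10.0 | 12.4 | 15.9 |
| 20.0 | 16.5 | 11.1 |
| 30.0 | 19.2 | 6.9 |
| 40.0 | 20.3 | 5.2 |

delta run (percent of the left-handed substrate and right-handed substrate together charged)

| time / d | left-handed product / % | left-handed substrate / % |
|---|---|---|
| 0.208 | 9.2 | 20.7 |
| 0.333 | 11.7 | 17.3 |
| 0.625 | 15.7 | 12.3 |
| 1.25 | 20.0 | 6.7 |
| 2.50 | 23.6 | 1.9 |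

zeta run (percent of the left-handed substrate and right-handed substrate together charged)

| time / d | left-handed product / % | left-handed substrate / % |
|---|---|---|
| 0.208 | 8.3 | 21.3 |
| 0.333 | 10.8 | 18.4 |
| 0.625 | 13.2 | 14.1 |
| 1.25 | 16.6 | 8.4 |
| 2.50 | 18.1 | 2.7 |

(each reading ± 0.3 percentage points)

- reagent is single-handed; left-handed substrate and right-handed substrate are mirror images of each other, charged as a racemate, each of them at the stated concentration
- the stated concentrations are those of everything mixed, before any reaction; amounts are the same in each set-up
- the feed brings no volume worth counting
- the earlier runs were made in a closed, stirred flask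
- the handed part of reagent does not stay in what it makes, so the products of the two hands are mirror images too

- the set-up with the highest amount of left-handed product at the outlet or at the end, in percent of the left-handed substrate and right-handed substrate together put in ("none" if the first two lie within 2 percentage points) (spring / noon / autumn / winter / none)
- amount of left-handed product at the outlet or at the end, in percent of the left-handed substrate and right-handed substrate together put in, spring
- amount of left-handed product at the outlet or at the end, in percent of the left-handed substrate and right-handed substrate together put in, noon
- amount of left-handed product at the outlet or at the end, in percent of the left-handed substrate and right-handed substrate together put in, autumn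
- amount of left-handed product at the outlet or at the end, in percent of the left-handed substrate and right-handed substrate together put in, winter

In the earlier runs, left-handed substrate goes with reagent into left-handed product, or somewhere we do not read. At the first readings of delta and zeta, substrate plus product comes to 29.9% and 29.6%, at substrate charges of 5 mM and 20 mM, so the unread loss goes with substrate. Each run had 22 mM of reagent, so whether that loss needs reagent is untested; we assume it does not.

At its last reading, beta has caught 0.453 of the left-handed substrate lost, which is odds of 0.829. Those odds per mM of reagent at hand are the pull 0.0377 mM⁻¹, a selectivity per unit of reagent. In noon, we count as at hand what is dosed within one mean life of the substrate.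

The inputs weigh unequally. The life read late in delta is 1.00 d; beta's 1.12 d would give noon 11.8%. Delta's catch, 0.491, would give 12.2%. Counting the whole charge as at hand would give 22.6%, which is our figure for spring. One life's dose is 7.36 mM, so we commit to 10.9% for noon. Counting the whole charge as at hand moves this estimate by 12 percentage points, more than beta's life or delta's catch moves it. We make no reckoning for the tanks.

The forecast names noon as best, with spring 22.5%, noon 27%, autumn 19% and winter 21%: “Dosing keeps early reagent low, which should blunt the side path”. Our noon differs from it by 16 points.

The simulation gives spring as best, with spring 22.2%, noon 10.4%, autumn 19.4% and winter 17.0%.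

    reagent + left-handed substrate → left-handed product (k = 0.0665 L mol⁻¹ min⁻¹)
    reagent + right-handed substrate → right-handed product (k = 0.0307 L mol⁻¹ min⁻¹)
    left-handed substrate ⇌ achiral form (K = 1.70, k = 0.00522 min⁻¹)
    right-handed substrate ⇌ achiral form (K = 1.70, k = 0.00522 min⁻¹)
    achiral form → waste (k = 9.21 × 10⁻⁴ min⁻¹)
    reagent ⇌ dormant form (K = 0.450, k = 0.00380 min⁻¹)
    left-handed product ⇌ right-handed product (k = 9.71 × 10⁻⁴ min⁻¹)

The neighbouring flask is noon with 88 mM of reagent, dosed over the same 3.00 d. The left-handed substrate still there at its end, 0.40% of its charge, gives a mean life of 0.543 d if the fall is taken as exponential, shorter than the 1.00 d read in delta. One life in that neighbouring flask brings 15.9 mM, so the pull gives odds of 0.600 and 18.7% of left-handed product. That neighbouring flask gives 22.9%, against 10.4% in noon.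

All runs were computed for substances that don't exist; scatter was added.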